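**Plan** (guaiane numbering: C1 and C5 are the ring-fusion carbons, C2–C4 complete the cyclopentane, C6–C10 the cycloheptane, C14 is the methylene on C10, C15 the methyl on C4, isopropyl on C7)
Retrosynthesis: acetates off; C10=C14 from a C10 ketone; O8 from conjugate borylation of a C8=C9 enone; then C2–C3 and C1–C5 are cut together (Prins–pinacol transform) to a cyclohexane C5–C10 (temporary C5–C10 bond) with a vinyl carbinol at C10 and an α-silyloxy aldehyde arm (C4, C3) on C5; C4–C5 is cut by an aldol to ethyl pyruvate, which leaves (S)-cryptone.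
Enabling feature: the oxygenated cyclopentane carbon C3 is 1,3 to ring-fusion carbon C1, and C1 is α to the methylene-bearing C10; with C10 as a ketone this is the 3-oxycyclopentyl ketone pattern left by a Prins cyclisation/1,2-shift, so the cycloheptane is a ring-expanded cyclohexane.
Forward: the six-membered ring C5–C10 first (isovaleraldehyde + methyl vinyl ketone), then C4/C3/C15 by aldol and C1/C2 by vinyl addition; one operation closes the cyclopentane and enlarges the cyclohexane to the cycloheptanone; O8 and C14 come last.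
Stereochemistry: C7 from an amine-catalysed Michael addition; C6 by epoxidation anti to isopropyl; C5 and C4 in a chelated aldol; C3 in the chair Prins transition state; C1 by equilibration to the trans ring fusion; C8 by borylation anti to isopropyl.

Key step: step 8

Remark: the trans-fused C10 ketone is assumed to be the more stable ring-fusion isomer (all ring substituents pseudo-equatorial); guaiane locants are also used for the monocyclic intermediates (ring carbons C5–C10).

**Step 1**
Reactants: 1 3-methylbutanal; 2 but-3-en-2-one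
Product: 4 (S)-cryptone, via keto aldehyde 3 (not isolated)
Conditions: (S)-2-[methoxy(diphenyl)methyl]pyrrolidine (5 mol %), ethyl 3,4-dihydroxybenzoate (20 mol %), neat, 4 °C; then LiOH, i-PrOH, rt
Reagents that add atoms: none
Why: Enamine-mediated Michael addition followed by intramolecular aldol condensation (Robinson annulation); the diarylprolinol ether shields one enamine face, so the isopropyl-bearing carbon (future C7) should form with S configuration.

**Step 2**
Reactants: 4 (S)-cryptone
Product: 5 trans-epoxy ketone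
Conditions: 30 % H2O2, NaOH (cat.), MeOH, 0 °C
Reagents that add atoms: hydrogen peroxide, OO
Why: Weitz–Scheffer nucleophilic epoxidation in which hydroperoxide should add to the β-carbon (C6) anti to the neighbouring isopropyl group, placing the future O6 trans to isopropyl.

**Step 3**
Reactants: 5 trans-epoxy ketone
Product: 6 bromo silyl ether
Conditions: Et3SiBr, CH2Cl2, −40 to 0 °C
Reagents that add atoms: bromotriethylsilane, CC[Si](Br)(CC)CC
Why: Halosilane opening of an epoxide: silylation of the epoxide oxygen and SN2 attack of bromide at the carbon α to the carbonyl (C5; C6 is shielded by isopropyl) should give the silylated bromohydrin with C6 unchanged.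

**Step 4**
Reactants: 6 bromo silyl ether; 7 ethyl pyruvate
Product: 8 aldol keto ester
Conditions: SmI2 (2.1 equiv), THF, −78 °C; then ethyl pyruvate, −78 °C; aq. NH4Cl
Reagents that add atoms: none
Why: Samarium Reformatsky reaction: reduction of the α-bromo ketone gives a regiodefined trivalent samarium enolate that should add to the pyruvate ketone anti to the C6 silyloxy group through a chelated Zimmerman–Traxler chair (ester carbonyl on samarium, methyl equatorial), setting C5 and the tertiary carbinol C4, while the pseudo-equatorial silyloxy group is poorly aligned for β-elimination.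

**Step 5**
Reactants: 8 aldol keto ester; 9 vinylmagnesium bromide
Product: 10 vinyl carbinol diol
Conditions: CeCl3 (anhydrous), vinylmagnesium bromide (3 equiv), THF, −78 °C
Reagents that add atoms: none
Why: Organocerium-mediated 1,2-addition to the ketone (the ester sits beside a metal alkoxide and should be left alone); equatorial attack should place the vinyl group trans to the C5 side chain and the new hydroxyl axial.

**Step 6**
Reactants: 10 vinyl carbinol diol
Product: 11 tris(triethylsilyl) ester
Conditions: Et3SiOTf (2.6 equiv), 2,6-lutidine, CH2Cl2, −20 °C to rt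
Reagents that add atoms: triethylsilyl trifluoromethanesulfonate, CC[Si](CC)(CC)OS(=O)(=O)C(F)(F)F
Why: Silyl triflate silylation of both tertiary alcohols, which blocks lactol formation with the later aldehyde and makes the C10 oxygen the silyloxy terminus needed for the pinacol shift.

**Step 7**
Reactants: 11 tris(triethylsilyl) ester
Product: 12 tris(triethylsilyl) aldehyde
Conditions: i-Bu2AlH (1.2 equiv), CH2Cl2, −78 °C; aqueous tartrate work-up
Reagents that add atoms: none
Why: Partial reduction of an α-silyloxy ester, whose tetrahedral aluminate is stable at −78 °C and should release the non-enolisable aldehyde only on work-up.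

**Step 8**
Reactants: 12 tris(triethylsilyl) aldehyde
Product: 14 trans-fused hydroazulenone, via cis-fused hydroazulenone 13 (not isolated)
Conditions: SnCl4 (1.2 equiv), CH2Cl2, −78 to −40 °C; aq. NaHCO3 work-up; then DBU (0.3 equiv), CH2Cl2, rt
Reagents that add atoms: none
Why: SnCl4 activates the aldehyde carbon C3, the terminal vinyl carbon C2 attacks it through a chair six-membered transition state (ring C10–C1–C2–C3–C4–C5), and the developing C1 cation is quenched by 1,2-shift of the ring bond C10–C5 to C1 with loss of the silyl group from the C10 oxygen, so C2–C3 and C1–C5 form in one operation. The closest known reaction type is the Prins–pinacol ring-enlarging cyclopentane annulation of 1-alkenyl-2-(2-oxoethyl)cycloalkanol silyl ethers. The cyclopentane arises by 6-endo-trig Prins closure followed by ring contraction, and the cycloheptanone by one-carbon ring expansion of the cyclohexane (C1 inserted between C10 and C5). C5 migrates with retention and C4 is untouched; C3 is set by the chair in which the tin-bound aldehyde oxygen is equatorial (3β-OH); C1 first forms cis (1αH) by suprafacial migration and is then equilibrated by DBU through the C10 enolate to the trans-fused ketone, in which the substituents on C5–C8 and C1 are all pseudo-equatorial. The step needs migration of C5 and not of C9, which the trans-diequatorial vinyl/side-chain arrangement should secure because the axial silyloxy group leaves only the C10–C5 bond aligned with the empty orbital at C1; an ene pathway is excluded because the vinyl group sits on a fully substituted carbon.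

**Step 9**
Reactants: 14 trans-fused hydroazulenone
Product: 16 C8=C9 enone, via bis(trimethylsilyl) enol ether 15 (not isolated)
Conditions: LiN(i-Pr)2 (2.3 equiv), Me3SiCl, THF, −78 °C; then Pd(OAc)2 (10 mol %), O2 (1 atm), DMSO, rt; citric acid, MeOH
Reagents that add atoms: none
Why: Kinetic enolisation at the C9 methylene with in situ silylation (O3 is silylated as well) and Saegusa oxidation should give the C8=C9 enone without touching the ring-fusion carbon C1.

**Step 10**
Reactants: 16 C8=C9 enone
Product: 17 8α-boryl ketone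
Conditions: CuCl (5 mol %), NaOt-Bu (10 mol %), Xantphos (5 mol %), B2pin2 (1.2 equiv), MeOH (2 equiv), THF, rt
Reagents that add atoms: bis(pinacolato)diboron, CC1(C)OB(OC1(C)C)B1OC(C)(C)C(C)(C)O1
Why: Copper-catalysed conjugate borylation in which the boryl–copper species should add to C8 anti to the adjacent C7 isopropyl group, installing a masked 8α-hydroxyl that tolerates the ylide of the next step.

**Step 11**
Reactants: 17 8α-boryl ketone
Product: 19 3β,8α-diol, via boryl alkene 18 (not isolated)
Conditions: Ph3PCH3Br, KOt-Bu, THF, 0 °C to rt; then 30 % H2O2, aq. NaOH, 0 °C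
Reagents that add atoms: methyltriphenylphosphonium bromide, C[P+](c1ccccc1)(c1ccccc1)c1ccccc1.[Br-]; hydrogen peroxide, OO
Why: Wittig methylenation of the C10 ketone followed by oxidation of the C–B bond, which proceeds with retention and should deliver the 8α-alcohol next to the new exocyclic methylene.

**Step 12**
Reactants: 19 3β,8α-diol
Product: 20 tetraol
Conditions: HF·pyridine, pyridine, THF, 0 °C to rt
Reagents that add atoms: none
Why: Fluoride-mediated desilylation should cleave the secondary (O6) and tertiary (O4) triethylsilyl ethers without affecting the exocyclic alkene.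

**Step 13**
Reactants: 20 tetraol
Product: 21 target triacetate
Conditions: Ac2O, pyridine, DMAP (cat.), CH2Cl2, 0 °C to rt
Reagents that add atoms: acetic anhydride, CC(=O)OC(C)=O
Why: Acylation of the three secondary alcohols (O3, O6, O8), while the hindered tertiary C4 hydroxyl should stay free under these mild conditions.

**Compound list**
1 | 3-methylbutanal (isovaleraldehyde) | CC(C)CC=O | starting material
2 | but-3-en-2-one (methyl vinyl ketone) | CC(=O)C=C | starting material
3 | (2S)-2-isopropyl-5-oxohexanal (formed in situ) | CC(=O)CC[C@@H](C(C)C)C=O | intermediate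
4 | (S)-cryptone, (4S)-4-isopropylcyclohex-2-en-1-one | O=C1CC[C@@H](C(C)C)C=C1 | intermediate
5 | (1S,5S,6S)-5-isopropyl-7-oxabicyclo[4.1.0]heptan-2-one (epoxide trans to isopropyl) | O=C1CC[C@@H](C(C)C)[C@@H]2O[C@H]12 | intermediate
6 | (2R,3S,4S)-2-bromo-4-isopropyl-3-(triethylsilyloxy)cyclohexan-1-one | O=C1CC[C@@H](C(C)C)[C@H](O[Si](CC)(CC)CC)[C@H]1Br | intermediate
7 | ethyl pyruvate (ethyl 2-oxopropanoate) | CCOC(=O)C(C)=O | starting material
8 | ethyl (2S)-2-hydroxy-2-[(1S,2S,3S)-3-isopropyl-6-oxo-2-(triethylsilyloxy)cyclohexyl]propanoate | O=C1CC[C@@H](C(C)C)[C@H](O[Si](CC)(CC)CC)[C@H]1[C@](C)(O)C(=O)OCC | intermediate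
9 | vinylmagnesium bromide | C=C[Mg]Br | starting material
10 | ethyl (2S)-2-[(1R,2S,3S,6R)-6-ethenyl-6-hydroxy-3-isopropyl-2-(triethylsilyloxy)cyclohexyl]-2-hydroxypropanoate | C=C[C@]1(O)CC[C@@H](C(C)C)[C@H](O[Si](CC)(CC)CC)[C@H]1[C@](C)(O)C(=O)OCC | intermediate
11 | ethyl (2S)-2-[(1R,2S,3S,6R)-6-ethenyl-3-isopropyl-2,6-bis(triethylsilyloxy)cyclohexyl]-2-(triethylsilyloxy)propanoate | C=C[C@]1(O[Si](CC)(CC)CC)CC[C@@H](C(C)C)[C@H](O[Si](CC)(CC)CC)[C@H]1[C@](C)(O[Si](CC)(CC)CC)C(=O)OCC | intermediate
12 | (2S)-2-[(1R,2S,3S,6R)-6-ethenyl-3-isopropyl-2,6-bis(triethylsilyloxy)cyclohexyl]-2-(triethylsilyloxy)propanal | C=C[C@]1(O[Si](CC)(CC)CC)CC[C@@H](C(C)C)[C@H](O[Si](CC)(CC)CC)[C@H]1[C@](C)(O[Si](CC)(CC)CC)C=O | intermediate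
13 | 3β-hydroxy-4α,6α-bis(triethylsilyloxy)-14-nor-1αH,5αH-guaian-10-one (cis-fused, formed in situ) | O=C1CC[C@@H](C(C)C)[C@H](O[Si](CC)(CC)CC)[C@@H]2[C@H]1C[C@H](O)[C@@]2(C)O[Si](CC)(CC)CC | intermediate
14 | 3β-hydroxy-4α,6α-bis(triethylsilyloxy)-14-nor-1βH,5αH-guaian-10-one (trans-fused) | O=C1CC[C@@H](C(C)C)[C@H](O[Si](CC)(CC)CC)[C@@H]2[C@@H]1C[C@H](O)[C@@]2(C)O[Si](CC)(CC)CC | intermediate
15 | 3β,10-bis(trimethylsilyloxy)-4α,6α-bis(triethylsilyloxy)-14-nor-1βH,5αH-guai-9-ene (formed in situ) | C[Si](C)(C)OC1=CC[C@@H](C(C)C)[C@H](O[Si](CC)(CC)CC)[C@@H]2[C@@H]1C[C@H](O[Si](C)(C)C)[C@@]2(C)O[Si](CC)(CC)CC | intermediate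
16 | 3β-hydroxy-4α,6α-bis(triethylsilyloxy)-14-nor-1βH,5αH-guai-8-en-10-one | O=C1C=C[C@@H](C(C)C)[C@H](O[Si](CC)(CC)CC)[C@@H]2[C@@H]1C[C@H](O)[C@@]2(C)O[Si](CC)(CC)CC | intermediate
17 | 3β-hydroxy-8α-(4,4,5,5-tetramethyl-1,3,2-dioxaborolan-2-yl)-4α,6α-bis(triethylsilyloxy)-14-nor-1βH,5αH-guaian-10-one | O=C1C[C@H](B3OC(C)(C)C(C)(C)O3)[C@@H](C(C)C)[C@H](O[Si](CC)(CC)CC)[C@@H]2[C@@H]1C[C@H](O)[C@@]2(C)O[Si](CC)(CC)CC | intermediate
18 | 8α-(4,4,5,5-tetramethyl-1,3,2-dioxaborolan-2-yl)-4α,6α-bis(triethylsilyloxy)-1βH,5αH-guai-10(14)-en-3β-ol (formed in situ) | C=C1C[C@H](B3OC(C)(C)C(C)(C)O3)[C@@H](C(C)C)[C@H](O[Si](CC)(CC)CC)[C@@H]2[C@@H]1C[C@H](O)[C@@]2(C)O[Si](CC)(CC)CC | intermediate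
19 | 4α,6α-bis(triethylsilyloxy)-1βH,5αH-guai-10(14)-ene-3β,8α-diol | C=C1C[C@H](O)[C@@H](C(C)C)[C@H](O[Si](CC)(CC)CC)[C@@H]2[C@@H]1C[C@H](O)[C@@]2(C)O[Si](CC)(CC)CC | intermediate
20 | 1βH,5αH-guai-10(14)-ene-3β,4α,6α,8α-tetraol | C=C1C[C@H](O)[C@@H](C(C)C)[C@H](O)[C@@H]2[C@@H]1C[C@H](O)[C@@]2(C)O | intermediate
21 | 3β,6α,8α-triacetoxy-1βH,5αH-guai-10(14)-en-4α-ol, (1S,3S,4S,5S,6S,7R,8S) in guaiane numbering | C=C1C[C@H](OC(C)=O)[C@@H](C(C)C)[C@H](OC(C)=O)[C@@H]2[C@@H]1C[C@H](OC(C)=O)[C@@]2(C)O | target

Total step count: 13. Longest linear sequence: 13 steps (from 1 and 2).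

**Steps most likely to fail**

Step 8. The cascade may be intercepted before the 1,2-shift: loss of the tertiary allylic silyloxy group, or chloride capture of the C1 cation, would compete if the monosubstituted vinyl group is too weak a nucleophile for the aldehyde. Fallback: the two bonds are made in separate operations from 12. N-Iodosuccinimide (CH2Cl2, −78 °C) would form an iodonium ion on the vinyl group and trigger the semipinacol shift of C5 from C10 to C1 with loss of the silyl group, giving (2S)-2-[(1S,2S,3S)-7-(iodomethyl)-3-isopropyl-6-oxo-2-(triethylsilyloxy)cycloheptyl]-2-(triethylsilyloxy)propanal F1. Bu3SnH with AIBN (benzene, 80 °C, slow addition) would then close the cyclopentane by 5-exo addition of the primary C2 radical to the aldehyde, giving 13. The DBU equilibration of step 8 brings the route back to 14.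

Step 4. The samarium enolate may expel the β-silyloxy group and return cryptone, or the facial selectivity at the new tertiary carbinol C4 may be poor. Fallback: a reagent-controlled catalytic aldol from 6. Zn and Me3SiCl (THF, 0 °C) would give the regiodefined enol silane triethyl{[(1S,6S)-6-isopropyl-3-(trimethylsilyloxy)cyclohex-2-en-1-yl]oxy}silane F2. A Mukaiyama aldol with ethyl pyruvate, catalysed by Cu(OTf)2 and (S,S)-2,2′-isopropylidenebis(4-tert-butyl-2-oxazoline) (THF, −78 °C, then 1 M HCl), should set C4 under catalyst control and return to 8.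

Step 10. The conjugate borylation may show poor facial selectivity on the flexible seven-membered enone, or the boryl ketone may lose boron under the basic conditions that follow. Fallback: oxygen is introduced as an epoxide from 16. t-BuOOH with DBU (CH2Cl2) should give, anti to isopropyl, 8α,9α-epoxy-3β-hydroxy-4α,6α-bis(triethylsilyloxy)-14-nor-1βH,5αH-guaian-10-one F3. Wittig methylenation (Ph3PCH3Br, KOt-Bu, THF) would give the vinyl epoxide 8α,9α-epoxy-4α,6α-bis(triethylsilyloxy)-1βH,5αH-guai-10(14)-en-3β-ol F4. Formate hydrogenolysis with zerovalent palladium (Pd2(dba)3, n-Bu3P, HCO2H, Et3N, dioxane) should deliver hydride to C9 of the allyl–palladium intermediate and return to 19.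

**Further compounds**
F1 | step 8 | (2S)-2-[(1S,2S,3S)-7-(iodomethyl)-3-isopropyl-6-oxo-2-(triethylsilyloxy)cycloheptyl]-2-(triethylsilyloxy)propanal (both epimers at the iodomethyl-bearing carbon) | O=C1CC[C@@H](C(C)C)[C@H](O[Si](CC)(CC)CC)[C@@H]([C@](C)(O[Si](CC)(CC)CC)C=O)C1CI
F2 | step 4 | triethyl{[(1S,6S)-6-isopropyl-3-(trimethylsilyloxy)cyclohex-2-en-1-yl]oxy}silane | C[Si](C)(C)OC1=C[C@@H](O[Si](CC)(CC)CC)[C@H](C(C)C)CC1
F3 | step 10 | 8α,9α-epoxy-3β-hydroxy-4α,6α-bis(triethylsilyloxy)-14-nor-1βH,5αH-guaian-10-one | O=C1[C@@H]3O[C@@H]3[C@@H](C(C)C)[C@H](O[Si](CC)(CC)CC)[C@@H]2[C@@H]1C[C@H](O)[C@@]2(C)O[Si](CC)(CC)CC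
F4 | step 10 | 8α,9α-epoxy-4α,6α-bis(triethylsilyloxy)-1βH,5αH-guai-10(14)-en-3β-ol | C=C1[C@@H]3O[C@@H]3[C@@H](C(C)C)[C@H](O[Si](CC)(CC)CC)[C@@H]2[C@@H]1C[C@H](O)[C@@]2(C)O[Si](CC)(CC)CC
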